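The readings were generated by integration from invented constants; scatter was added.

1. Winter's run held more target per side product than spring's: 0.997 at 6.00 h against 0.457 at 5.00 h, or twice as much, on twice the partner.

| setting | winter | spring | Friday's | Tuesday's | Wednesday's | Sunday's |
|---|---|---|---|---|---|---|
| starting material | 20 mM | 20 mM | 20 mM | 20 mM | 20 mM | 20 mM |
| partner | 0.50 equiv | 0.25 equiv | 0.500 equiv (fed, over 5.0 h) | 0.500 equiv (in portions, 5, over 5.0 h) | 0.500 equiv (fed, over 5.0 h) | 0.500 equiv |
| temperature | 80 °C | 80 °C | 80 °C | 80 °C |  | 80 °C |
| remark | run made earlier | run made earlier | all else is in the flask from the start; the feed brings no volume worth counting | first portion at the start, last at 5.0 h | the addition at 40 °C, then warmed to 80 °C; the feed brings no volume worth counting | everything together at the start |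
| time |  |  | 25 h | 25 h | 25 h | 25 h |

| run | time / h | target / % | side product / % |
|---|---|---|---|
| winter | 6.00 | 33.8 | 33.9 |
| winter | 12.0 | 32.8 | 41.9 |
| winter | 20.0 | 29.4 | 47.8 |
| winter | 25.0 | 27.1 | 51.1 |
| spring | 1.00 | 9.5 | 16.3 |
| spring | 2.50 | 15.5 | 28.8 |
| spring | 5.00 | 18.4 | 40.3 |
| spring | 8.00 | 18.7 | 48.7 |

(each reading ± 0.3 percentage points)

- percentages count the starting material that a species holds: one side product counts as two
- the earlier runs do not show what temperature does; that part of a forecast is a guess

- the best flask by share of target in target plus side product; "all alike" if 1.5 percentage points covers them all (Friday's / Tuesday's / Wednesday's / Sunday's / all alike)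
- share of target in target plus side product at the end, Friday's
- share of target in target plus side product at the end, Tuesday's
- share of target in target plus side product at the end, Wednesday's
- share of target in target plus side product at the end, Sunday's

2. Dividing each ratio by its equivalents, I read a selectivity factor of 1.91. I defined N as that factor times c(partner)/c(starting material), with c(partner) counting what has gone in so far and both taken on the charge of starting material. N is the target formed per side product formed, as a reading of these runs, and control crosses from side product to target at N = 1.

3. Winter's N is 0.955, close to that crossing. One number was not enough, though: winter's ratio fell to 0.530 at 25.0 h, while target sank to 27.1%. N reads the build-up, not the later drift.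

4. During a steady feed, the amount delivered so far averages half the charge, so I put Friday's at N = 0.478 as an average over the feed, below the crossing. Tuesday's portions also average half the charge, so I expected Tuesday's to match Friday's. N holds no temperature, so it is silent on Wednesday's.

5. The forecast chose Wednesday's: 30% for Friday's, 31.5% for Tuesday's, 37% for Wednesday's and 34.7% for Sunday's. Its ground was “Selectivity therefore needs high partner while starting material is abundant, so dosing hurts”.

6. The flasks gave Wednesday's as best: 30.3% for Friday's, 30.5% for Tuesday's, 37.3% for Wednesday's and 34.9% for Sunday's.

    2 starting material → side product (k = 0.0864 M⁻¹ min⁻¹, Ea = 57.0 kJ mol⁻¹)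
    starting material + partner ⇌ target (K = 720 M⁻¹, k = 0.475 M⁻¹ min⁻¹, Ea = 55.0 kJ mol⁻¹, ΔH = −4.00 kJ mol⁻¹)
    partner + target → over-reaction product (k = 0.0635 M⁻¹ min⁻¹, Ea = 79.0 kJ mol⁻¹)
    (constants at 80 °C)

Friday's held 0.479 target per side product at 5.00 h, against N = 0.478. The neighbouring flask, Friday's with 2.00 equiv of partner, reckons to N = 1.91, above the crossing. At 25.0 h the neighbouring flask held target 14.3% and side product 30.8%, a share of 31.7%. In the neighbouring flask, target plus over-reaction product stood at 2.20 per side product, and over-reaction product held 53.5%.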